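**Assumption:** the SMILES defines a cis-fused decalin (angular Me and H-10 syn), i.e. the C-5 epimer of ilimaquinone, with (1R,2S,4aR,8aS) configuration on the decalin. I build it exactly as drawn.

## Retrosynthetic overview
1. The C–C bond from the benzylic CH2 to the hydroxyquinone is made last, by decarboxylative radical addition of acid 16 (via redox-active ester 17) to 2-hydroxy-5-methoxybenzoquinone 20. Quinone 20 comes from tetramethoxybenzene 18 by CAN oxidative dearomatization and mono-hydrolysis.
2. Acid 16 comes from a cis-decalin bis-enone (7) by double α-alkylation at C-9, reduction of both enone C=C bonds, and two carbonyl manipulations.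
3. Key step: a prochiral 4,4-disubstituted cyclohexa-2,5-dienone (6) undergoes a desymmetrizing intramolecular vinylogous Michael addition. This closes ring A and sets the quaternary C-5 and H-10 cis in one operation.
4. Dienone 6 is made from the commercial keto-ester ketal 1 (methylation, Weinreb ketone synthesis, deprotection, IBX). Ring B pre-exists; ring A forms in step 6.

Numbering covers substrates, intermediates and the target. Simple reagents are identified inline by name and SMILES.

## Route

**Step 1**
Reactants: 1 ethyl 1,4-dioxaspiro[4.5]decane-8-carboxylate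
Product: 2 ethyl 8-methyl-1,4-dioxaspiro[4.5]decane-8-carboxylate
Conditions: LDA, THF, −78 °C; then MeI, −78 → 0 °C
Reagents that add atoms: iodomethane, CI
Why: ester enolate C-alkylation installs the future C-5 methyl on the carbon that becomes quaternary.

**Step 2**
Reactants: 2
Product: 3 N-methoxy-N,8-dimethyl-1,4-dioxaspiro[4.5]decane-8-carboxamide
Conditions: MeNHOMe·HCl, i-PrMgCl, THF, −20 °C → rt
Reagents that add atoms: N,O-dimethylhydroxylamine, CNOC
Why: Grignard-mediated amidation (Williams) converts the hindered ester to the Weinreb amide.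

**Step 3**
Reactants: 3
Product: 4 (E)-1-(8-methyl-1,4-dioxaspiro[4.5]decan-8-yl)but-2-en-1-one
Conditions: (E)-MeCH=CHMgBr, THF, 0 °C
Reagents that add atoms: (E)-1-propenylmagnesium bromide, C/C=C/[Mg]Br
Why: Weinreb ketone synthesis gives the crotonoyl ketone with no over-addition. The crotonoyl γ-CH3 is the future ring-A nucleophile.

**Step 4**
Reactants: 4
Product: 5 (E)-4-methyl-4-crotonoylcyclohexan-1-one
Conditions: PPTS, acetone/H2O, 60 °C
Reagents that add atoms: water, O
Why: mild acetal hydrolysis unmasks the ring ketone and leaves the enone untouched.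

**Step 5**
Reactants: 5
Product: 6 (E)-4-crotonoyl-4-methylcyclohexa-2,5-dien-1-one (achiral, mirror-symmetric)
Conditions: IBX (2.5 equiv), DMSO/PhF, 80 °C
Reagents that add atoms: none
Why: IBX dehydrogenation (Nicolaou) converts a 4,4-disubstituted cyclohexanone into the cross-conjugated dienone. The two enones are enantiotopic.

**Step 6 (key step)**
Reactants: 6
Product: 7 cis-fused bicyclic bis-enone, O=C1C=CC[C@H]2CC(=O)C=C[C@@]12C. Angular Me and H-10 are syn, ring A is Ca(=O)–Cb=Cc–Cd, and ring B is the remaining enone.
Conditions: 9-amino-9-deoxy-epi-quinidine or 9-amino-9-deoxy-epi-quinine (20 mol %), 2-fluorobenzoic acid (40 mol %), PhMe, 25 °C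
Reagents that add atoms: none
Why: the crotonoyl enone is converted into a dienamine, or a dienolate under base catalysis, whose γ-carbon adds 6-membered-ring-forming to the β-carbon of one enantiotopic dienone C=C. The tether on C-4 can only deliver C-γ to the adjacent β-carbon from the same face as itself, so the ring fusion is necessarily cis (angular Me and H-10 syn). The chiral catalyst chooses which enone reacts and so fixes the absolute configuration; the pseudoenantiomer of catalyst giving 7 as drawn is used.
Proposed new method: mechanism is dienamine (or dienolate) γ-attack onto a cyclohexadienone. The closest known reactions are amine-catalysed desymmetrizing intramolecular Michael additions to 4,4-disubstituted cyclohexadienones and dienamine-catalysed vinylogous Michael additions of enones.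

**Step 7**
Reactants: 7
Product: 8 C-9 monomethylated bis-enone, O=C1C=CC[C@H]2C(C)C(=O)C=C[C@@]12C (C-9 epimeric; the centre is re-enolized next step)
Conditions: LDA, THF, −78 °C; MeI, −78 → −20 °C
Reagents that add atoms: iodomethane, CI
Why: in 7 only C-9 carries an enolizable α-H. The ring-A ketone has no α-H, and the γ-CH2 is kinetically much less acidic. Kinetic enolate alkylation therefore occurs only at C-9.

**Step 8**
Reactants: 8
Product: 9 C-9 quaternary bis-enone, O=C1C=CC[C@H]2[C@](C)(CC(=O)OC)C(=O)C=C[C@@]12C (CH2CO2Me syn to angular Me and H-10, C-9 Me anti)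
Conditions: LiHMDS, THF/HMPA, −78 °C; BrCH2CO2Me, −78 → 0 °C
Reagents that add atoms: methyl bromoacetate, COC(=O)CBr
Why: the planar C-9 enolate is alkylated trans to the adjacent C1–C10 ring-A bond, i.e. from the convex face. This puts CH2CO2Me up (syn to Me-5) and pushes the C-9 methyl down, as in the target. Stereochemistry is set by 1,2-induction.

**Step 9**
Reactants: 9
Product: 10 saturated cis-diketone, O=C1CCC[C@H]2[C@](C)(CC(=O)OC)C(=O)CC[C@@]12C
Conditions: H2 (1 atm), 10% Pd/C, EtOAc, rt
Reagents that add atoms: none
Why: hydrogenation of both enone C=C bonds creates no stereocentres, and all existing centres are non-epimerizable.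

**Step 10**
Reactants: 10
Product: 11 C-4 ketal, C12(OCCO2)CCC[C@H]3[C@](C)(CC(=O)OC)C(=O)CC[C@@]13C
Conditions: (Me3SiOCH2)2, TMSOTf (cat.), CH2Cl2, −78 → 0 °C
Reagents that add atoms: 1,2-bis(trimethylsiloxy)ethane, C[Si](C)(C)OCCO[Si](C)(C)C
Why: Noyori ketalization at low temperature protects the less hindered C-4 ketone. The C-8 ketone is flanked by the quaternary C-9 bearing two substituents, so it is more hindered.

**Step 11**
Reactants: 11
Product: 12 C-8 methylene, C12(OCCO2)CCC[C@H]3[C@](C)(CC(=O)OC)C(=C)CC[C@@]13C
Conditions: Ph3PCH3Br, KOt-Bu, PhMe, 80 °C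
Reagents that add atoms: methylenetriphenylphosphorane, C=P(c1ccccc1)(c1ccccc1)c1ccccc1
Why: Wittig methylenation of the hindered ketone; the ketal, ester and quaternary centres are untouched.

**Step 12**
Reactants: 12
Product: 13 C-8 methyl, C12(OCCO2)CCC[C@H]3[C@](C)(CC(=O)OC)[C@@H](C)CC[C@@]13C
Conditions: H2 (50 psi), PtO2, EtOAc, rt
Reagents that add atoms: none
Why: axial delivery of H to C-8 from the open top face, in the chair where CH2CO2Me is equatorial and the C-9 Me is axial down, leaves the new CH3 down, cis to Me-9. This is heterogeneous hydrogenation of a 1,1-disubstituted alkene.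

**Step 13**
Reactants: 13
Product: 14 C-4 ketone, O=C1CCC[C@H]2[C@](C)(CC(=O)OC)[C@@H](C)CC[C@@]12C
Conditions: PPTS, acetone/H2O, 60 °C
Reagents that add atoms: water, O
Why: acetal hydrolysis; no alkene remains to be affected.

**Step 14**
Reactants: 14
Product: 15 methyl ester with exocyclic C4=CH2, C=C1CCC[C@H]2[C@](C)(CC(=O)OC)[C@@H](C)CC[C@@]12C
Conditions: Ph3PCH3Br, KOt-Bu, THF, 0 °C → rt
Reagents that add atoms: methylenetriphenylphosphorane, C=P(c1ccccc1)(c1ccccc1)c1ccccc1
Why: Wittig olefination installs the exocyclic methylene last, so it is never exposed to hydrogenation.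

**Step 15**
Reactants: 15
Product: 16 acid, C=C1CCC[C@H]2[C@](C)(CC(=O)O)[C@@H](C)CC[C@@]12C
Conditions: LiOH, THF/MeOH/H2O, 50 °C
Reagents that add atoms: lithium hydroxide, [Li+].[OH-]
Why: saponification under basic conditions avoids acid-induced cationic rearrangement of the exocyclic alkene next to the quaternary centre.

**Step 16**
Reactants: 16
Product: 17 N-hydroxyphthalimide ester, C=C1CCC[C@H]2[C@](C)(CC(=O)ON3C(=O)c4ccccc4C3=O)[C@@H](C)CC[C@@]12C
Conditions: NHPI, DIC, DMAP (cat.), CH2Cl2, rt
Reagents that add atoms: N-hydroxyphthalimide, O=C1c2ccccc2C(=O)N1O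
Why: carbodiimide esterification gives a redox-active ester, which is a clean source of the primary neopentyl radical.

**Step 17**
Reactants: 18 1,2,4,5-tetramethoxybenzene
Product: 19 2,5-dimethoxy-1,4-benzoquinone
Conditions: CAN (2.2 equiv), MeCN/H2O, 0 °C
Reagents that add atoms: water, O
Why: oxidative demethylation of the para-dimethoxy pair dearomatizes the electron-rich arene (CAN oxidation).

**Step 18**
Reactants: 19
Product: 20 2-hydroxy-5-methoxy-1,4-benzoquinone
Conditions: NaOH (1.0 equiv), THF/H2O, rt; then HCl
Reagents that add atoms: sodium hydroxide, [Na+].[OH-]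
Why: 19 is C2h-symmetric, so addition–elimination at either vinylogous ester gives one product (symmetry of the precursor, no regiochemistry issue).

**Step 19**
Reactants: 17 and 20
Product: 21 target, C=C1CCC[C@H]2[C@](C)(CC3=C(O)C(=O)C=C(OC)C3=O)[C@@H](C)CC[C@@]12C
Conditions: Ru(bpy)3Cl2 (2 mol %), Hantzsch ester, DMSO, blue LEDs, rt; then air
Reagents that add atoms: none
Why: single-electron reduction of 17 expels phthalimide and CO2 to give the neopentyl radical CH2•. It adds to C-3 of 20, the carbon adjacent to the OH and the more electrophilic of the two free quinone positions, and air re-oxidizes the hydroquinone.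
Proposed new method: decarboxylative Giese-type addition of a primary radical to a hydroxyquinone. The closest known reaction is redox-active-ester alkylation of quinones.

## Checks
- **Structure:** 21 is the target. It has the cis-decalin, exocyclic C4=CH2, the three methyls at C5/C9/C8 and CH2Ar on C9. The quinone is 2-hydroxy-5-methoxy with the CH2 at C-3.
- **Atom accounting:** 6 is an isomer of 7 (C11H12O2). The CH2 units of the ester side chain and the two methylenes are accounted for. The acid's C15 skeleton (after CO2 loss) plus the C7 quinone gives C22H30O4.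
- **Stereocentres:** C-5 and C-10 are set cis in step 6. C-9 is set in step 8, and C-8 in step 12. Every later step is non-epimerizing.
- **Functional group survival:** steps 10–13 do not touch the exocyclic methylene because it is installed in step 14. Saponification is done in base.

## Compound list
| # | Name | SMILES | Role |
|---|---|---|---|
| 1 | ethyl 1,4-dioxaspiro[4.5]decane-8-carboxylate | CCOC(=O)C1CCC2(CC1)OCCO2 | starting material |
| 2 | ethyl 8-methyl-1,4-dioxaspiro[4.5]decane-8-carboxylate | CCOC(=O)C1(C)CCC2(CC1)OCCO2 | intermediate |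
| 3 | Weinreb amide of 2 | CON(C)C(=O)C1(C)CCC2(CC1)OCCO2 | intermediate |
| 4 | (E)-crotonoyl ketone ketal | C/C=C/C(=O)C1(C)CCC2(CC1)OCCO2 | intermediate |
| 5 | 4-methyl-4-crotonoylcyclohexanone | C/C=C/C(=O)C1(C)CCC(=O)CC1 | intermediate |
| 6 | 4-crotonoyl-4-methylcyclohexa-2,5-dienone | C/C=C/C(=O)C1(C)C=CC(=O)C=C1 | intermediate |
| 7 | cis-8a-methyl-4,4a,5,8a-tetrahydronaphthalene-1,6-dione (bis-enone) | O=C1C=CC[C@H]2CC(=O)C=C[C@@]12C | intermediate |
| 8 | C-9 methyl bis-enone | O=C1C=CC[C@H]2C(C)C(=O)C=C[C@@]12C | intermediate |
| 9 | C-9 quaternary bis-enone ester | O=C1C=CC[C@H]2[C@](C)(CC(=O)OC)C(=O)C=C[C@@]12C | intermediate |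
| 10 | saturated cis-diketone ester | O=C1CCC[C@H]2[C@](C)(CC(=O)OC)C(=O)CC[C@@]12C | intermediate |
| 11 | C-4 ketal of 10 | C12(OCCO2)CCC[C@H]3[C@](C)(CC(=O)OC)C(=O)CC[C@@]13C | intermediate |
| 12 | C-8 methylene ketal | C12(OCCO2)CCC[C@H]3[C@](C)(CC(=O)OC)C(=C)CC[C@@]13C | intermediate |
| 13 | C-8 methyl ketal | C12(OCCO2)CCC[C@H]3[C@](C)(CC(=O)OC)[C@@H](C)CC[C@@]13C | intermediate |
| 14 | C-4 ketone ester | O=C1CCC[C@H]2[C@](C)(CC(=O)OC)[C@@H](C)CC[C@@]12C | intermediate |
| 15 | exo-methylene methyl ester | C=C1CCC[C@H]2[C@](C)(CC(=O)OC)[C@@H](C)CC[C@@]12C | intermediate |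
| 16 | exo-methylene carboxylic acid | C=C1CCC[C@H]2[C@](C)(CC(=O)O)[C@@H](C)CC[C@@]12C | intermediate |
| 17 | NHPI ester of 16 | C=C1CCC[C@H]2[C@](C)(CC(=O)ON3C(=O)c4ccccc4C3=O)[C@@H](C)CC[C@@]12C | intermediate |
| 18 | 1,2,4,5-tetramethoxybenzene | COc1cc(OC)c(OC)cc1OC | starting material (aromatic) |
| 19 | 2,5-dimethoxy-1,4-benzoquinone | COC1=CC(=O)C(OC)=CC1=O | intermediate |
| 20 | 2-hydroxy-5-methoxy-1,4-benzoquinone | COC1=CC(=O)C(O)=CC1=O | intermediate |
| 21 | 2-hydroxy-5-methoxy-3-{[(1R,2S,4aR,8aS)-1,2,4a-trimethyl-5-methylidenedecahydronaphthalen-1-yl]methyl}-1,4-benzoquinone | C=C1CCC[C@H]2[C@](C)(CC3=C(O)C(=O)C=C(OC)C3=O)[C@@H](C)CC[C@@]12C | target |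

## Step count
- Total steps: 19.
- Longest linear sequence: 17 steps (steps 1–16, then 19). The quinone branch (steps 17–18) runs in parallel.

## Three steps most likely to fail
1. **Step 6, enantioselective vinylogous Michael cyclization.** The hindered crotonoyl ketone may not form the dienamine, and the facial and enantio control is unproven.
   - Fallback: change strategy and start from commercial (R)-Wieland–Miescher ketone. Build the 5-methyl enone, and obtain the cis-fused decalin by Pd/C hydrogenation of the Δ4a,5 enone from the face syn to the angular Me. The C-9 and C-8 steps then follow as above, with the C-9 stereochemistry re-checked for the new ring-fusion conformation.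
2. **Step 12, C-8 methyl stereochemistry by hydrogenation.** The hindered exocyclic alkene may hydrogenate slowly or from the wrong face.
   - Fallback: set C-8 by a radical route instead. Add MeLi/CeCl3 to the C-8 ketone, convert the tertiary alcohol to a methyl oxalate, and reduce it under Barton–McCombie-type conditions, with H-atom transfer from the open face.
3. **Step 19, regioselective decarboxylative radical addition.** The radical could add at C-6 of the quinone or cyclize onto the exocyclic methylene.
   - Fallback: couple 17 under Ni catalysis with the arylzinc from 18 (Negishi-type decarboxylative arylation of the redox-active ester). Then oxidize with CAN, which reproduces the 2,5-dimethoxyquinone, and demethylate the OMe adjacent to the alkyl chain. If neither works, use the classical aldehyde/aryllithium coupling.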